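**Plan**

1. Numbering: enone ring C1 (C=O), C2=C3, C4 (CH–OMe), C5 (CH2), C6 (quaternary); side chain C7 (CH–CH3), C8 (CH–OH, aryl).
2. Enabling feature: C2 is a single CH wedged between C1 and C3, so the six-membered ring is the five-membered ring C1–C3–C4–C5–C6 with one carbon slipped into its C1–C3 bond. C6 carries no hydrogen, so that cyclopentanone can enolise only toward C3.
3. Retrosynthesis: cut C1–C2 and C2–C3 (dibromocarbene taken out of a silyl enol ether; the C2 bromine is a leftover), then C1–C3 (sulfonyl carbanion onto a lactone carbonyl), then C6–allyl and C6–C5 (two lactone enolate alkylations), then C7–C8 (crotylboration of veratraldehyde).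
4. Forward order of rings: γ-lactone O–C1–C6–C7–C8 first; cyclopentanone second (closing C1–C3 opens the lactone and frees the C8 oxygen); cyclohexenone last by one-carbon ring expansion; debromination and desilylation finish.
5. Stereochemistry: C7 and C8 from a (Z)-crotylborane with isopinocampheyl ligands (syn, reagent control); C6 from allylation of the cis-lactone enolate anti to the C7 methyl and C8 aryl groups; C4 from (S)-glycidol, bought as its trityl ether.

Key step: step 13

Remark: the labels C1–C8 of the target are used for the same atoms in every intermediate; the trityl ether of (S)-glycidol and (−)-Ipc2BOMe are taken as purchased; the first alkylation product is carried on as formed because its C6 configuration is erased in the following enolisation.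

**Step 1**
Reactants: 1 veratraldehyde; 2 cis-but-2-ene
Product: 6 (1S,2R)-1-(3,4-dimethoxyphenyl)-2-methylbut-3-en-1-ol, via (Z)-crotylpotassium 3 (not isolated), via (Z)-crotylborane 4 (not isolated), via borinate ester 5 (not isolated)
Conditions: KOC(CH3)3, n-BuLi, THF, −78 → −45 °C; (−)-Ipc2BOMe, −78 °C; BF3·OEt2; then 1, −78 °C; NaOH, H2O2
Reagents that add atoms: none
Why: Brown crotylboration: the (Z)-crotylborane reacts through a closed chair (Zimmerman–Traxler) transition state, so the Z geometry gives the syn C7/C8 product, and the isopinocampheyl ligands derived from (+)-α-pinene direct the transfer to the Si face of the aldehyde, setting C8 (S) and with it C7 (R).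

**Step 2**
Reactants: 6 (1S,2R)-1-(3,4-dimethoxyphenyl)-2-methylbut-3-en-1-ol
Product: 8 (1S,2R)-1-(3,4-dimethoxyphenyl)-2-methylbutane-1,4-diol, via alkylborane 7 (not isolated)
Conditions: 9-BBN, THF, 0 °C → rt; NaOH, H2O2
Reagents that add atoms: hydrogen peroxide (OO)
Why: Anti-Markovnikov hydroboration of the terminal alkene with the bulky borane, then oxidation of the C–B bond with retention, should place the hydroxyl on the terminal carbon (the future C1) without touching C7 or C8.

**Step 3**
Reactants: 8 (1S,2R)-1-(3,4-dimethoxyphenyl)-2-methylbutane-1,4-diol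
Product: 10 (4R,5S)-5-(3,4-dimethoxyphenyl)-4-methyloxolan-2-one (cis-lactone), via lactol 9 (not isolated)
Conditions: TEMPO (cat.), PhI(OAc)2, CH2Cl2, rt
Reagents that add atoms: none
Why: Oxoammonium (TEMPO) oxidation is selective for the primary alcohol; the aldehyde closes onto the C8 hydroxyl to lactol 9 and is oxidised once more, a standard oxidative lactonisation of 1,4-diols that keeps the cis relationship of C7 and C8.

**Step 4**
Reactants: 11 (R)-2-[(trityloxy)methyl]oxirane (trityl ether of (S)-glycidol)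
Product: 13 (S)-[2-methoxy-3-(trityloxy)propyl](phenyl)sulfane, via sodium alkoxide 12 (not isolated)
Conditions: PhSH, NaH, DMF, 0 °C → rt; then MeI, 0 °C
Reagents that add atoms: thiophenol (Sc1ccccc1); iodomethane (CI)
Why: The thiolate opens the terminal epoxide at its CH2 carbon (SN2, the stereocentre is not attacked) and the secondary alkoxide 12 is methylated in the same flask (Williamson ether synthesis); a trityl ether cannot migrate to the neighbouring alkoxide.

**Step 5**
Reactants: 13 (S)-[2-methoxy-3-(trityloxy)propyl](phenyl)sulfane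
Product: 14 (S)-2-methoxy-3-(phenylsulfanyl)propan-1-ol
Conditions: TsOH·H2O (cat.), MeOH/CH2Cl2, rt
Reagents that add atoms: none
Why: Acid-catalysed methanolysis of the trityl ether (stabilised trityl cation) should free the primary alcohol while the methyl ether and the sulfide stay inert.

**Step 6**
Reactants: 14 (S)-2-methoxy-3-(phenylsulfanyl)propan-1-ol
Product: 15 (S)-2-methoxy-3-(phenylsulfanyl)propyl trifluoromethanesulfonate
Conditions: Tf2O, 2,6-lutidine, CH2Cl2, −78 °C; used at once
Reagents that add atoms: trifluoromethanesulfonic anhydride (O=S(=O)(OS(=O)(=O)C(F)(F)F)C(F)(F)F)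
Why: Standard triflation of a primary alcohol; the aryl sulfide is too weak a nucleophile to close a four-membered thietanium ring at −78 °C, and the triflate is not stored.

**Step 7**
Reactants: 10 (4R,5S)-5-(3,4-dimethoxyphenyl)-4-methyloxolan-2-one; 15 (S)-2-methoxy-3-(phenylsulfanyl)propyl trifluoromethanesulfonate
Product: 16 (3R,4R,5S)-5-(3,4-dimethoxyphenyl)-3-[(2S)-2-methoxy-3-(phenylsulfanyl)propyl]-4-methyloxolan-2-one (major 3,4-trans epimer)
Conditions: LiN(i-Pr)2, THF, −78 °C; then 15, −78 → −40 °C
Reagents that add atoms: none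
Why: Alkylation of the lactone lithium enolate at C6 by a primary triflate (SN2), reactive enough for this β-branched, β-oxygenated electrophile at low temperature; the group should enter mainly anti to the C7 methyl, but C6 is planarised again in step 8, so both epimers serve.

**Step 8**
Reactants: 16 (3R,4R,5S)-5-(3,4-dimethoxyphenyl)-3-[(2S)-2-methoxy-3-(phenylsulfanyl)propyl]-4-methyloxolan-2-one; 17 allyl bromide
Product: 18 (3S,4R,5S)-3-allyl-5-(3,4-dimethoxyphenyl)-3-[(2S)-2-methoxy-3-(phenylsulfanyl)propyl]-4-methyloxolan-2-one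
Conditions: LiN(i-Pr)2, THF/DMPU, −78 °C; then 17, −78 → −30 °C
Reagents that add atoms: none
Why: Second lactone enolate alkylation: allyl bromide should approach the planar C6 enolate from the face opposite to the C7 methyl and the C8 aryl group, which sit on the same face of the cis-lactone, so the quaternary centre C6 (S) is set by substrate control; the sulfur is carried as the sulfide here because a sulfone would offer a second acidic site.

**Step 9**
Reactants: 18 (3S,4R,5S)-3-allyl-5-(3,4-dimethoxyphenyl)-3-[(2S)-2-methoxy-3-(phenylsulfanyl)propyl]-4-methyloxolan-2-one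
Product: 20 (3S,4R,5S)-3-allyl-5-(3,4-dimethoxyphenyl)-3-[(2S)-2-methoxy-3-(phenylsulfonyl)propyl]-4-methyloxolan-2-one, via sulfoxide 19 (not isolated)
Conditions: (NH4)6Mo7O24·4H2O (cat.), 30% H2O2, EtOH, 0 °C → rt
Reagents that add atoms: hydrogen peroxide (OO)
Why: Molybdate-catalysed peroxide oxidation should take the sulfide through sulfoxide 19 to the sulfone, while the monosubstituted alkene, the lactone and the dimethoxyarene do not react under these conditions.

**Step 10**
Reactants: 20 (3S,4R,5S)-3-allyl-5-(3,4-dimethoxyphenyl)-3-[(2S)-2-methoxy-3-(phenylsulfonyl)propyl]-4-methyloxolan-2-one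
Product: 21 (2S,4S)-2-allyl-2-[(1S,2R)-1-(3,4-dimethoxyphenyl)-1-hydroxypropan-2-yl]-4-methoxy-5-(phenylsulfonyl)cyclopentan-1-one (epimers at the sulfonyl carbon)
Conditions: LiN(i-Pr)2 (2.2 equiv), THF, −78 °C; AcOH quench at −78 °C
Reagents that add atoms: none
Why: Dieckmann-type intramolecular acylation of an α-sulfonyl carbanion (5-exo-trig): the lithiated sulfone carbon C3 attacks the lactone carbonyl C1, the tetrahedral intermediate collapses with release of the C8 alkoxide, and deprotonation of the β-keto sulfone makes the closure irreversible; at −78 °C ring closure should outrun loss of the β-methoxy group, as it does when lithiated β-alkoxy sulfones are trapped by carbonyl compounds in Julia couplings.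

**Step 11**
Reactants: 21 (2S,4S)-2-allyl-2-[(1S,2R)-1-(3,4-dimethoxyphenyl)-1-hydroxypropan-2-yl]-4-methoxy-5-(phenylsulfonyl)cyclopentan-1-one
Product: 22 (2S,4S)-2-allyl-2-[(1S,2R)-1-(3,4-dimethoxyphenyl)-1-hydroxypropan-2-yl]-4-methoxycyclopentan-1-one
Conditions: SmI2, THF/MeOH, −78 °C
Reagents that add atoms: none
Why: Reductive desulfonylation of a β-keto sulfone by single-electron transfer; the samarium enolate is protonated at once by methanol at −78 °C, so the β-methoxy group should not be eliminated and no stereocentre is touched.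

**Step 12**
Reactants: 22 (2S,4S)-2-allyl-2-[(1S,2R)-1-(3,4-dimethoxyphenyl)-1-hydroxypropan-2-yl]-4-methoxycyclopentan-1-one
Product: 24 (3S,5S)-5-allyl-5-[(1S,2R)-1-(3,4-dimethoxyphenyl)-1-(triethylsilyloxy)propan-2-yl]-3-methoxy-1-(triethylsilyloxy)cyclopent-1-ene, via C8 silyl ether ketone 23 (not isolated)
Conditions: Et3SiOTf, Et3N, CH2Cl2, −78 → 0 °C
Reagents that add atoms: triethylsilyl trifluoromethanesulfonate (CC[Si](CC)(CC)OS(=O)(=O)C(F)(F)F)
Why: Silyl triflate and amine silylate the C8 alcohol first (ketone 23) and then turn the ketone into its silyl enol ether by soft enolisation, without a free enolate that could eject methoxide; only C3 carries α-hydrogens, so a single regioisomer can form.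

**Step 13**
Reactants: 24 (3S,5S)-5-allyl-5-[(1S,2R)-1-(3,4-dimethoxyphenyl)-1-(triethylsilyloxy)propan-2-yl]-3-methoxy-1-(triethylsilyloxy)cyclopent-1-ene; 25 bromoform
Product: 28 (4S,6S)-6-allyl-2-bromo-6-[(1S,2R)-1-(3,4-dimethoxyphenyl)-1-(triethylsilyloxy)propan-2-yl]-4-methoxycyclohex-2-en-1-one, via dibromocarbene 26 (not isolated), via dibromocyclopropane 27 (not isolated)
Conditions: KOC(CH3)3, pentane, −30 °C → rt
Reagents that add atoms: none
Why: Dibromocarbene 26, formed from 25 by α-elimination, adds in a concerted [2+1] step to the electron-rich C1=C3 double bond of the enol ether and so makes the bonds C1–C2 and C2–C3 of the siloxy-dibromocyclopropane 27. On warming, the bromide endo to the five-membered ring leaves while the C1–C3 fusion bond opens in a disrotatory two-electron electrocyclic process pushed by the silyloxy group, and the resulting O-silylated 2-bromoenone (1-siloxy-2-bromoallyl cation) loses its silyl group to tert-butoxide or bromide. The closest known reaction type is the dihalocarbene ring expansion of cyclic silyl enol ethers to 2-halocycloalk-2-enones. Only the three-membered ring is closed, by cheletropic cycloaddition; the six-membered ring is not made by cyclisation but grows out of the five-membered ring when the shared bond breaks under release of cyclopropane strain. No new stereocentre survives, since the two transient cyclopropane centres C1 and C3 return to sp2, and C4, C6, C7 and C8 are not touched. The step needs a single enol ether regioisomer (secured by C6 having no hydrogen), addition to the enol ether in preference to the allyl group (secured by the electrophilic carbene meeting the donor-substituted alkene, with only a small excess of 25) and survival of a methoxy group next to an incipient enolate (secured by the sparingly soluble base in pentane at low temperature and by the triethylsilyl group, which resists alkoxide better than trimethylsilyl).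

**Step 14**
Reactants: 28 (4S,6S)-6-allyl-2-bromo-6-[(1S,2R)-1-(3,4-dimethoxyphenyl)-1-(triethylsilyloxy)propan-2-yl]-4-methoxycyclohex-2-en-1-one
Product: 29 (4S,6S)-6-allyl-6-[(1S,2R)-1-(3,4-dimethoxyphenyl)-1-(triethylsilyloxy)propan-2-yl]-4-methoxycyclohex-2-en-1-one
Conditions: Pd(PPh3)4 (cat.), Bu3SnH, toluene, rt
Reagents that add atoms: none
Why: Hydrodebromination catalysed by zerovalent palladium (oxidative addition into the vinyl C–Br bond, hydride transfer from tin, reductive elimination); at room temperature hydride capture should be faster than carbopalladation of the allyl group or conjugate reduction of the enone.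

**Step 15**
Reactants: 29 (4S,6S)-6-allyl-6-[(1S,2R)-1-(3,4-dimethoxyphenyl)-1-(triethylsilyloxy)propan-2-yl]-4-methoxycyclohex-2-en-1-one
Product: 30 (4S,6S)-6-allyl-6-[(1S,2R)-1-(3,4-dimethoxyphenyl)-1-hydroxypropan-2-yl]-4-methoxycyclohex-2-en-1-one (CNP0138111.1)
Conditions: HF·pyridine, pyridine, THF, 0 °C
Reagents that add atoms: none
Why: Fluoride cleavage of the triethylsilyl ether under buffered, non-basic conditions, chosen because the γ-methoxy enone is sensitive to base.

**Compound list**

1 | veratraldehyde (3,4-dimethoxybenzaldehyde) | COc1ccc(C=O)cc1OC | starting material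
2 | cis-but-2-ene | C/C=C\C | starting material
3 | (Z)-but-2-en-1-ylpotassium | C/C=C\C[K] | intermediate
4 | (Z)-crotylbis(isopinocampheyl)borane, Ipc groups from (+)-α-pinene | C/C=C\CB([C@@H]1C[C@@H]2C[C@H]([C@H]1C)C2(C)C)[C@@H]1C[C@@H]2C[C@H]([C@H]1C)C2(C)C | intermediate
5 | bis(isopinocampheyl)borinate ester of alcohol 6 | C=C[C@@H](C)[C@H](OB([C@@H]1C[C@@H]2C[C@H]([C@H]1C)C2(C)C)[C@@H]1C[C@@H]2C[C@H]([C@H]1C)C2(C)C)c1ccc(OC)c(OC)c1 | intermediate
6 | (1S,2R)-1-(3,4-dimethoxyphenyl)-2-methylbut-3-en-1-ol | C=C[C@@H](C)[C@H](O)c1ccc(OC)c(OC)c1 | intermediate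
7 | (1S,2R)-4-(9-borabicyclo[3.3.1]nonan-9-yl)-1-(3,4-dimethoxyphenyl)-2-methylbutan-1-ol | B1(CC[C@@H](C)[C@H](O)c3ccc(OC)c(OC)c3)C2CCCC1CCC2 | intermediate
8 | (1S,2R)-1-(3,4-dimethoxyphenyl)-2-methylbutane-1,4-diol | OCC[C@@H](C)[C@H](O)c1ccc(OC)c(OC)c1 | intermediate
9 | (4R,5S)-5-(3,4-dimethoxyphenyl)-4-methyloxolan-2-ol (both anomers) | OC1C[C@@H](C)[C@H](O1)c2ccc(OC)c(OC)c2 | intermediate
10 | (4R,5S)-5-(3,4-dimethoxyphenyl)-4-methyloxolan-2-one (cis) | O=C1C[C@@H](C)[C@H](O1)c2ccc(OC)c(OC)c2 | intermediate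
11 | (R)-2-[(trityloxy)methyl]oxirane (trityl ether of (S)-glycidol) | c1ccccc1C(c1ccccc1)(c1ccccc1)OC[C@H]1CO1 | starting material
12 | sodium (S)-1-(phenylsulfanyl)-3-(trityloxy)propan-2-olate | c1ccccc1C(c1ccccc1)(c1ccccc1)OC[C@H]([O-])CSc1ccccc1.[Na+] | intermediate
13 | (S)-[2-methoxy-3-(trityloxy)propyl](phenyl)sulfane | c1ccccc1C(c1ccccc1)(c1ccccc1)OC[C@H](OC)CSc1ccccc1 | intermediate
14 | (S)-2-methoxy-3-(phenylsulfanyl)propan-1-ol | OC[C@H](OC)CSc1ccccc1 | intermediate
15 | (S)-2-methoxy-3-(phenylsulfanyl)propyl trifluoromethanesulfonate | FC(F)(F)S(=O)(=O)OC[C@H](OC)CSc1ccccc1 | intermediate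
16 | (3R,4R,5S)-5-(3,4-dimethoxyphenyl)-3-[(2S)-2-methoxy-3-(phenylsulfanyl)propyl]-4-methyloxolan-2-one (major 3,4-trans epimer) | O=C1O[C@H](c2ccc(OC)c(OC)c2)[C@H](C)[C@H]1C[C@H](OC)CSc3ccccc3 | intermediate
17 | allyl bromide | C=CCBr | starting material
18 | (3S,4R,5S)-3-allyl-5-(3,4-dimethoxyphenyl)-3-[(2S)-2-methoxy-3-(phenylsulfanyl)propyl]-4-methyloxolan-2-one | C=CC[C@@]1(C[C@H](OC)CSc3ccccc3)C(=O)O[C@H](c2ccc(OC)c(OC)c2)[C@@H]1C | intermediate
19 | (3S,4R,5S)-3-allyl-5-(3,4-dimethoxyphenyl)-3-[(2S)-2-methoxy-3-(phenylsulfinyl)propyl]-4-methyloxolan-2-one (both sulfur epimers) | C=CC[C@@]1(C[C@H](OC)CS(=O)c3ccccc3)C(=O)O[C@H](c2ccc(OC)c(OC)c2)[C@@H]1C | intermediate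
20 | (3S,4R,5S)-3-allyl-5-(3,4-dimethoxyphenyl)-3-[(2S)-2-methoxy-3-(phenylsulfonyl)propyl]-4-methyloxolan-2-one | C=CC[C@@]1(C[C@H](OC)CS(=O)(=O)c3ccccc3)C(=O)O[C@H](c2ccc(OC)c(OC)c2)[C@@H]1C | intermediate
21 | (2S,4S)-2-allyl-2-[(1S,2R)-1-(3,4-dimethoxyphenyl)-1-hydroxypropan-2-yl]-4-methoxy-5-(phenylsulfonyl)cyclopentan-1-one (C5 epimers) | C=CC[C@@]1([C@@H](C)[C@H](O)c2ccc(OC)c(OC)c2)C[C@H](OC)C(S(=O)(=O)c3ccccc3)C1=O | intermediate
22 | (2S,4S)-2-allyl-2-[(1S,2R)-1-(3,4-dimethoxyphenyl)-1-hydroxypropan-2-yl]-4-methoxycyclopentan-1-one | C=CC[C@@]1([C@@H](C)[C@H](O)c2ccc(OC)c(OC)c2)C[C@H](OC)CC1=O | intermediate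
23 | (2S,4S)-2-allyl-2-[(1S,2R)-1-(3,4-dimethoxyphenyl)-1-(triethylsilyloxy)propan-2-yl]-4-methoxycyclopentan-1-one | C=CC[C@@]1([C@@H](C)[C@H](O[Si](CC)(CC)CC)c2ccc(OC)c(OC)c2)C[C@H](OC)CC1=O | intermediate
24 | (3S,5S)-5-allyl-5-[(1S,2R)-1-(3,4-dimethoxyphenyl)-1-(triethylsilyloxy)propan-2-yl]-3-methoxy-1-(triethylsilyloxy)cyclopent-1-ene | C=CC[C@@]1([C@@H](C)[C@H](O[Si](CC)(CC)CC)c2ccc(OC)c(OC)c2)C[C@H](OC)C=C1O[Si](CC)(CC)CC | intermediate
25 | bromoform | BrC(Br)Br | starting material
26 | dibromocarbene | Br[C]Br | intermediate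
27 | 6,6-dibromo-1-(triethylsilyloxy)bicyclo[3.1.0]hexane adduct of 24 (CBr2 bridging C1 and C3, ring fusion cis on either face, the four stereocentres of 24 unchanged) | C=CC[C@@]1([C@@H](C)[C@H](O[Si](CC)(CC)CC)c2ccc(OC)c(OC)c2)C[C@H](OC)C3C(Br)(Br)C13O[Si](CC)(CC)CC | intermediate
28 | (4S,6S)-6-allyl-2-bromo-6-[(1S,2R)-1-(3,4-dimethoxyphenyl)-1-(triethylsilyloxy)propan-2-yl]-4-methoxycyclohex-2-en-1-one | C=CC[C@@]1([C@@H](C)[C@H](O[Si](CC)(CC)CC)c2ccc(OC)c(OC)c2)C[C@H](OC)C=C(Br)C1=O | intermediate
29 | (4S,6S)-6-allyl-6-[(1S,2R)-1-(3,4-dimethoxyphenyl)-1-(triethylsilyloxy)propan-2-yl]-4-methoxycyclohex-2-en-1-one | C=CC[C@@]1([C@@H](C)[C@H](O[Si](CC)(CC)CC)c2ccc(OC)c(OC)c2)C[C@H](OC)C=CC1=O | intermediate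
30 | (4S,6S)-6-allyl-6-[(1S,2R)-1-(3,4-dimethoxyphenyl)-1-hydroxypropan-2-yl]-4-methoxycyclohex-2-en-1-one (CNP0138111.1) | C=CC[C@@]1([C@@H](C)[C@H](O)c2ccc(OC)c(OC)c2)C[C@H](OC)C=CC1=O | target

**Step count**

Total: 15 steps. Longest linear sequence: 12 steps (steps 1–3 and 7–15; the branch through steps 4–6 and 7–15 is equally long).

**Steps most likely to fail**

Step 10 (closure of the five-membered ring). The lithiated β-methoxy sulfone may lose methoxide (E1cB, giving a vinyl sulfone) before it attacks the hindered lactone carbonyl next to the quaternary centre. The fallback lowers the oxidation level of the acceptor so that closure is fast at −78 °C. It sets out from 20. LiBH4 (THF/MeOH) should reduce the lactone to the sulfone diol F1, and Et3SiOTf/2,6-lutidine should give the bis(triethylsilyl) ether F2. Swern oxidation ((COCl)2, DMSO, then Et3N) is known to convert a primary triethylsilyl ether directly into the aldehyde while a secondary one stays, which should give the aldehyde F3. KN(SiMe3)2 in THF at −78 °C should then close the ring by addition of the sulfonyl carbanion to the non-enolisable aldehyde (the first half of a Julia olefination), giving the β-hydroxy sulfone F4. Dess–Martin periodinane should oxidise this to the β-keto sulfone F5, and SmI2 in THF/MeOH should remove the sulfonyl group. The fallback comes back to the route at ketone 23, which is taken to 24 with Et3SiOTf/Et3N as in step 12.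

Step 13 (ring expansion). Excess carbene may also cyclopropanate the allyl group, or tert-butoxide may attack silicon and release the potassium enolate, which then expels the C4 methoxide. The fallback replaces the dihalocarbene and the strong base by a zinc carbenoid and an oxidative ring opening of the same C1–C3 bond. It sets out from 24. Et2Zn/CH2I2 in CH2Cl2 at 0 °C (Simmons–Smith reaction, fastest at the enol ether) should give the siloxycyclopropane F6. FeCl3 in DMF at 0 °C should cleave the fusion bond by one-electron oxidation and deliver the ring-expanded 3-chloro ketone F7. NaOAc in MeOH should then eliminate hydrogen chloride. The fallback comes back to the route at 29 and leaves no bromine to remove.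

Step 12 (double silylation). The silyl triflate may ionise the methoxy group, at the ketone stage or at the allylic position of the enol ether once formed, so that methanol is lost and a cyclopentenone results. The fallback inserts the extra carbon with a diazoalkane, so the five-membered ketone is never enolised. It sets out from 22. Et3SiCl/imidazole in DMF should give 23, here isolated. Me3SiCHN2/AlMe3 in CH2Cl2 at −78 → −20 °C, with protodesilylation on work-up, should give the ring-expanded cyclohexanone F8; the CH2 carbon C3 migrates in preference to the quaternary C6, and the methoxy group is now γ to the carbonyl and cannot be eliminated. LiN(i-Pr)2/Me3SiCl at −78 °C should give the silyl enol ether F9, which can only form toward the new C2. Pd(OAc)2 in MeCN (Saegusa–Ito oxidation) should then introduce the C2=C3 double bond. The fallback comes back to the route at 29.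

**Further compounds**

F1 | step 10 | (2S,4S)-2-allyl-2-[(1S,2R)-1-(3,4-dimethoxyphenyl)-1-hydroxypropan-2-yl]-4-methoxy-5-(phenylsulfonyl)pentan-1-ol | C=CC[C@](CO)(C[C@H](OC)CS(=O)(=O)c3ccccc3)[C@@H](C)[C@H](O)c2ccc(OC)c(OC)c2
F2 | step 10 | bis(triethylsilyl) ether of F1 | C=CC[C@](CO[Si](CC)(CC)CC)(C[C@H](OC)CS(=O)(=O)c3ccccc3)[C@@H](C)[C@H](O[Si](CC)(CC)CC)c2ccc(OC)c(OC)c2
F3 | step 10 | (2S,4S)-2-allyl-2-[(1S,2R)-1-(3,4-dimethoxyphenyl)-1-(triethylsilyloxy)propan-2-yl]-4-methoxy-5-(phenylsulfonyl)pentanal | C=CC[C@](C=O)(C[C@H](OC)CS(=O)(=O)c3ccccc3)[C@@H](C)[C@H](O[Si](CC)(CC)CC)c2ccc(OC)c(OC)c2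
F4 | step 10 | (2S,4S)-2-allyl-2-[(1S,2R)-1-(3,4-dimethoxyphenyl)-1-(triethylsilyloxy)propan-2-yl]-4-methoxy-5-(phenylsulfonyl)cyclopentan-1-ol (mixture at C1 and C5) | C=CC[C@@]1([C@@H](C)[C@H](O[Si](CC)(CC)CC)c2ccc(OC)c(OC)c2)C[C@H](OC)C(S(=O)(=O)c3ccccc3)C1O
F5 | step 10 | (2S,4S)-2-allyl-2-[(1S,2R)-1-(3,4-dimethoxyphenyl)-1-(triethylsilyloxy)propan-2-yl]-4-methoxy-5-(phenylsulfonyl)cyclopentan-1-one (C5 epimers) | C=CC[C@@]1([C@@H](C)[C@H](O[Si](CC)(CC)CC)c2ccc(OC)c(OC)c2)C[C@H](OC)C(S(=O)(=O)c3ccccc3)C1=O
F6 | step 13 | 1-(triethylsilyloxy)bicyclo[3.1.0]hexane from 24 (CH2 bridging C1 and C3, the four stereocentres of 24 unchanged) | C=CC[C@@]1([C@@H](C)[C@H](O[Si](CC)(CC)CC)c2ccc(OC)c(OC)c2)C[C@H](OC)C3CC13O[Si](CC)(CC)CC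
F7 | step 13 | (2S,4S)-2-allyl-5-chloro-2-[(1S,2R)-1-(3,4-dimethoxyphenyl)-1-(triethylsilyloxy)propan-2-yl]-4-methoxycyclohexan-1-one (C5 epimers) | C=CC[C@@]1([C@@H](C)[C@H](O[Si](CC)(CC)CC)c2ccc(OC)c(OC)c2)C[C@H](OC)C(Cl)CC1=O
F8 | step 12 | (2S,4R)-2-allyl-2-[(1S,2R)-1-(3,4-dimethoxyphenyl)-1-(triethylsilyloxy)propan-2-yl]-4-methoxycyclohexan-1-one | C=CC[C@@]1([C@@H](C)[C@H](O[Si](CC)(CC)CC)c2ccc(OC)c(OC)c2)C[C@H](OC)CCC1=O
F9 | step 12 | (4R,6S)-6-allyl-6-[(1S,2R)-1-(3,4-dimethoxyphenyl)-1-(triethylsilyloxy)propan-2-yl]-4-methoxy-1-(trimethylsilyloxy)cyclohex-1-ene | C=CC[C@@]1([C@@H](C)[C@H](O[Si](CC)(CC)CC)c2ccc(OC)c(OC)c2)C[C@H](OC)CC=C1O[Si](C)(C)C
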